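**Strategy.** Ring A is closed onto an enantioenriched ring B in a one-pot acylative [3+3] annulation. A neopentyl organozinc at C1 is acylated by 3-methylbut-2-enoyl chloride (C1–C2), and the new β,β-dimethyl enone is then attacked at C4 by C5, the γ-carbon of a ring-B silyl dienol ether (C4–C5, vinylogous Mukaiyama–Michael). The step exploits the 1,3-relationship of C1 and C5 across quaternary C10 and the acyl carbon/β-carbon pattern of C2 and gem-dimethyl C4 in ring A. The precursor is a monocyclic iodomethyl cyclohexadienyl silyl ether. C10 stems from a CBS reduction relayed through a cyclopropane; C5, C3 and C9 are adjusted afterwards by substrate control.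

Key step: step 8

**Remarks**
- Drimane numbering is used for all bicyclic compounds: ring A = C1–C5 and C10, ring B = C5–C10, C11 = the CH2O carbon on C9. Compounds before step 13 lack the C8 methyl.
- The 2-methylbut-2-enoate of the target is taken as the Z isomer (angelate), as the SMILES specifies.
- Where a stereocenter is re-set later (C5 in 14 and 15; C3 and C9 up to 17), the compound is drawn as the epimer expected to predominate; the other epimer converges in step 11.

**Route**

Step 1
Reactants: 1 3-methylcyclohex-2-en-1-one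
Product: 2 (S)-3-methylcyclohex-2-en-1-ol
Conditions: (R)-2-methyl-CBS-oxazaborolidine (10 mol %), catecholborane, toluene, −78 °C
Reagents that add atoms: none
Why: Corey–Bakshi–Shibata reduction, in which the alkenyl group acts as the large substituent so that the (R)-catalyst should give the (S)-carbinol, the one stereocenter set by catalysis.

Step 2
Reactants: 2 (S)-3-methylcyclohex-2-en-1-ol
Product: 3 (1R,2S,6S)-6-methylbicyclo[4.1.0]heptan-2-ol
Conditions: Et2Zn, CH2I2, CH2Cl2, 0 °C
Reagents that add atoms: diiodomethane ICI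
Why: Hydroxyl-directed Simmons–Smith (Furukawa) cyclopropanation delivers the methylene (future C1) syn to the zinc alkoxide and so fixes the quaternary carbon (future C10).

Step 3
Reactants: 3 (1R,2S,6S)-6-methylbicyclo[4.1.0]heptan-2-ol
Product: 4 (1R,6S)-6-methylbicyclo[4.1.0]heptan-2-one
Conditions: Dess–Martin periodinane, NaHCO3, CH2Cl2, rt
Reagents that add atoms: none
Why: Dess–Martin oxidation of the secondary alcohol leaves the cyclopropane and both stereocenters untouched.

Step 4
Reactants: 4 (1R,6S)-6-methylbicyclo[4.1.0]heptan-2-one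
Product: 6 (2R,3R)-2-(hydroxymethyl)-3-(iodomethyl)-3-methylcyclohexan-1-one, via γ-iodo trimethylsilyl enol ether 5 (not isolated)
Conditions: TMSI, CH2Cl2, −78 to 0 °C; then 37 % aq. HCHO, Yb(OTf)3 (10 mol %), THF, rt
Reagents that add atoms: iodotrimethylsilane C[Si](C)(C)I; formaldehyde C=O
Why: Iodide opens the silyl-activated cyclopropyl ketone at the unhindered CH2 (strain-driven homoconjugate opening of the exo bond that overlaps the carbonyl), and the regiodefined silyl enol ether then undergoes Mukaiyama hydroxymethylation anti to the CH2I group, which sets C9 provisionally.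

Step 5
Reactants: 6 (2R,3R)-2-(hydroxymethyl)-3-(iodomethyl)-3-methylcyclohexan-1-one
Product: 7 (2R,3R)-2-[(tert-butyldiphenylsilyloxy)methyl]-3-(iodomethyl)-3-methylcyclohexan-1-one
Conditions: TBDPSCl, imidazole, DMF, 0 °C to rt
Reagents that add atoms: tert-butyl(chloro)diphenylsilane CC(C)(C)[Si](Cl)(c1ccccc1)c1ccccc1
Why: Silylation of the primary alcohol under weakly basic conditions avoids alkoxide or enolate formation next to the γ-iodide.

Step 6
Reactants: 7 (2R,3R)-2-[(tert-butyldiphenylsilyloxy)methyl]-3-(iodomethyl)-3-methylcyclohexan-1-one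
Product: 9 (5R,6R)-6-[(tert-butyldiphenylsilyloxy)methyl]-5-(iodomethyl)-5-methylcyclohex-2-en-1-one, via kinetic trimethylsilyl enol ether 8 (not isolated)
Conditions: LDA, TMSCl, THF, −78 °C; then Pd(OAc)2, MeCN, rt
Reagents that add atoms: none
Why: Saegusa–Ito oxidation, in which kinetic deprotonation takes the unhindered C7 methylene (C9 is tertiary and hindered) and palladium diacetate then gives the C6=C7 enone.

Step 7
Reactants: 9 (5R,6R)-6-[(tert-butyldiphenylsilyloxy)methyl]-5-(iodomethyl)-5-methylcyclohex-2-en-1-one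
Product: 10 linear tert-butyldimethylsilyl dienol ether of 9 (C8–OTBS, C7=C8 and C5=C6)
Conditions: TBSOTf, Et3N, CH2Cl2, 0 °C
Reagents that add atoms: tert-butyldimethylsilyl trifluoromethanesulfonate CC(C)(C)[Si](C)(C)OS(=O)(=O)C(F)(F)F
Why: Soft enolisation under equilibrating conditions should give the through-conjugated 2-silyloxy-1,3-diene by loss of a C5 proton, which makes C5 nucleophilic.

Step 8
Reactants: 10 linear tert-butyldimethylsilyl dienol ether of 9; 11 3-methylbut-2-enoyl chloride
Product: 14 cis-fused bicyclic enone (ring A: C2 TBS enol ether C2=C3 and gem-dimethyl C4; ring B: C8 ketone conjugated with C6=C7; H5 cis to the C10 methyl), via alkylzinc iodide 12 (not isolated), via C1-acylated dienol ether 13 (not isolated)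
Conditions: Zn dust (TMSCl-activated), THF, 45 °C; Pd(PPh3)4 (5 mol %), 11, 0 °C to rt; solvent switched to CH2Cl2; TBSOTf (0.3 equiv), −78 to −40 °C; NaHCO3 quench
Reagents that add atoms: none
Why: Zinc inserts into the neopentyl C1–I bond (no β-hydrogen, dienol ether inert), and Negishi acylation of this alkylzinc by 11 under zerovalent palladium catalysis forms C1–C2 and the mesityl-oxide-like enone 13. The silyl triflate then activates that enone and the ring-B 2-silyloxydiene attacks C4 through its γ-carbon C5 with transfer of the silyl group to O2; the closest known reactions are Lewis-acid-mediated Mukaiyama–Michael additions of silyl enol ethers to mesityl oxide and γ-selective reactions of silyl dienol ethers. Ring A closes 6-endo-trig, since the C3=C4 bond lies inside the new ring. C4 becomes the quaternary gem-dimethyl carbon without a new stereocenter, whereas C5 is formed by axial attack from the face of the C1 tether and is therefore expected cis to the C10 methyl, which is accepted because C5 is re-set in steps 10 and 11. Site selectivity is secured by geometry: attack of C5 on the carbonyl carbon C2 would need a four-membered ring and attack through the α-carbon C7 an eight-membered bridged ring. Acylation occurs only at C1 because only the C–Zn bond transmetalates to palladium, and the regiodefined C2=C3 silyl enol ether that results is what later directs oxygen to C3.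

Step 9
Reactants: 14 cis-fused bicyclic enone with C2 TBS enol ether
Product: 15 cis-fused 3-(tert-butyldimethylsilyloxy) 2,8-diketone with the C6=C7 enone (3-OTBS cis to the C10 methyl)
Conditions: mCPBA, NaHCO3, CH2Cl2, −20 °C
Reagents that add atoms: 3-chloroperoxybenzoic acid OOC(=O)c1cccc(Cl)c1
Why: Rubottom oxidation epoxidises the only electron-rich alkene (the C2=C3 silyl enol ether) and silyl migration gives the α-silyloxy ketone with oxygen regiospecifically at C3, attack being expected from the face away from the axial C6 branch of the cis-fused ring system.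

Step 10
Reactants: 15 cis-fused 3-silyloxy diketone
Product: 17 β,γ-unsaturated diketone (C5=C6 alkene, C8 and C2 ketones, 3-OTBS), via bis(trimethylsilyl) enol ether 16 (not isolated)
Conditions: TMSOTf, Et3N, CH2Cl2, 0 °C to rt; then TBAF, AcOH, THF, −78 °C
Reagents that add atoms: none
Why: Thermodynamic silylation gives the linear dienol ether in which C5 is sp2 (the cis ring fusion is erased), and buffered fluoride releases the dienolate, which should be protonated kinetically at the α-carbon C7 (deconjugation of an enone through its dienol ether).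

Step 11
Reactants: 17 β,γ-unsaturated diketone
Product: 19 trans-fused saturated 2,8-diketone (3-OTBS and C11 equatorial, both cis to the C10 methyl; H5 trans to it), the minor epimer of 17 converging via 3-epimeric trans-fused diketone 18 (not isolated)
Conditions: Mn(dpm)3 (10 mol %), PhSiH3, t-BuOOH, i-PrOH, rt; then DBU, toluene, 40 °C
Reagents that add atoms: none
Why: Metal-hydride hydrogen-atom-transfer hydrogenation (Shenvi type) puts H on C6 and the tertiary C5 radical should take its hydrogen axially from the face anti to the C10 and C4 axial methyls, giving the trans fusion; DBU then equilibrates the enolisable C3 and C9 centers to their equatorial configurations.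

Step 12
Reactants: 19 trans-fused saturated 2,8-diketone
Product: 20 C7=C8 enol triflate (8-OTf) of 19
Conditions: LDA, THF, −78 °C; then PhNTf2
Reagents that add atoms: N-phenylbis(trifluoromethanesulfonimide) O=S(=O)(N(c1ccccc1)S(=O)(=O)C(F)(F)F)C(F)(F)F
Why: Kinetic enolate triflation, in which the base should take the unhindered C7 proton because both α-positions of the C2 ketone are neopentylic and C9 is tertiary.

Step 13
Reactants: 20 C7=C8 enol triflate
Product: 21 (3S,5S,9R,10R)-3-(tert-butyldimethylsilyloxy)-11-(tert-butyldiphenylsilyloxy)drim-7-en-2-one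
Conditions: PdCl2(dppf) (5 mol %), trimethylboroxine, K2CO3, dioxane, 80 °C
Reagents that add atoms: trimethylboroxine CB1OB(C)OB(C)O1
Why: Suzuki–Miyaura methylation of the enol triflate installs the C8 methyl with the double bond fixed at C7=C8 and tolerates the ketone.

Step 14
Reactants: 21 bis-silyl ether of the drimenone diol
Product: 22 (3S,5S,9R,10R)-3,11-dihydroxydrim-7-en-2-one
Conditions: HF·pyridine, pyridine, THF, 0 °C to rt
Reagents that add atoms: none
Why: Fluoride-mediated cleavage of both silyl ethers under non-basic conditions avoids α-ketol isomerisation.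

Step 15
Reactants: 22 (3S,5S,9R,10R)-3,11-dihydroxydrim-7-en-2-one; 23 umbelliferone (7-hydroxy-2H-chromen-2-one)
Product: 24 (3S,5S,9R,10R)-3-hydroxy-11-(2-oxo-2H-chromen-7-yloxy)drim-7-en-2-one
Conditions: PPh3, DIAD, THF, 0 °C to rt
Reagents that add atoms: none
Why: Mitsunobu etherification, in which the acidic phenol displaces the activated primary C11 hydroxyl while the hindered secondary C3 hydroxyl stays free and no stereocenter is touched.

Step 16
Reactants: 24 coumarin ether alcohol; 25 angelic acid ((Z)-2-methylbut-2-enoic acid)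
Product: 27 CNP0111364.1, (3S,5S,9R,10R)-3-angeloyloxy-11-(2-oxo-2H-chromen-7-yloxy)drim-7-en-2-one, via angelic 2,4,6-trichlorobenzoic anhydride 26 (not isolated)
Conditions: 2,4,6-trichlorobenzoyl chloride, Et3N, toluene, rt; then 24, 80 °C
Reagents that add atoms: none
Why: Yamaguchi esterification through the mixed anhydride without nucleophilic catalyst, conditions under which the Z geometry of the angeloyl group should be kept and C3 is not inverted.

**Compound list**

1 | 3-methylcyclohex-2-en-1-one | CC1=CC(=O)CCC1 | starting material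
2 | (S)-3-methylcyclohex-2-en-1-ol | CC1=C[C@@H](O)CCC1 | intermediate
3 | (1R,2S,6S)-6-methylbicyclo[4.1.0]heptan-2-ol | C1[C@@]2(C)[C@@H]1[C@@H](O)CCC2 | intermediate
4 | (1R,6S)-6-methylbicyclo[4.1.0]heptan-2-one | C1[C@@]2(C)[C@@H]1C(=O)CCC2 | intermediate
5 | (R)-3-(iodomethyl)-3-methyl-1-(trimethylsilyloxy)cyclohex-1-ene | IC[C@@]1(C)C=C(O[Si](C)(C)C)CCC1 | intermediate
6 | (2R,3R)-2-(hydroxymethyl)-3-(iodomethyl)-3-methylcyclohexan-1-one | IC[C@@]1(C)[C@H](CO)C(=O)CCC1 | intermediate
7 | (2R,3R)-2-[(tert-butyldiphenylsilyloxy)methyl]-3-(iodomethyl)-3-methylcyclohexan-1-one | IC[C@@]1(C)[C@H](CO[Si](c2ccccc2)(c2ccccc2)C(C)(C)C)C(=O)CCC1 | intermediate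
8 | kinetic trimethylsilyl enol ether of 7 (enol double bond toward the ring CH2, C7=C8) | IC[C@@]1(C)[C@H](CO[Si](c2ccccc2)(c2ccccc2)C(C)(C)C)C(O[Si](C)(C)C)=CCC1 | intermediate
9 | (5R,6R)-6-[(tert-butyldiphenylsilyloxy)methyl]-5-(iodomethyl)-5-methylcyclohex-2-en-1-one | IC[C@@]1(C)[C@H](CO[Si](c2ccccc2)(c2ccccc2)C(C)(C)C)C(=O)C=CC1 | intermediate
10 | linear TBS dienol ether of 9 (2-silyloxycyclohexa-1,3-diene; C9 and C10 as in 9) | IC[C@@]1(C)[C@H](CO[Si](c2ccccc2)(c2ccccc2)C(C)(C)C)C(O[Si](C)(C)C(C)(C)C)=CC=C1 | intermediate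
11 | 3-methylbut-2-enoyl chloride | CC(C)=CC(Cl)=O | starting material
12 | alkylzinc iodide from 10 (C1–ZnI) | I[Zn]C[C@@]1(C)[C@H](CO[Si](c2ccccc2)(c2ccccc2)C(C)(C)C)C(O[Si](C)(C)C(C)(C)C)=CC=C1 | intermediate
13 | C1-acylated dienol ether (4-methyl-2-oxopent-3-enyl side chain on C10) | CC(C)=CC(=O)C[C@@]1(C)[C@H](CO[Si](c2ccccc2)(c2ccccc2)C(C)(C)C)C(O[Si](C)(C)C(C)(C)C)=CC=C1 | intermediate
14 | cis-fused bicyclic enone: C2 TBS enol ether (C2=C3), gem-dimethyl C4, C8 ketone with C6=C7, C9 CH2OTBDPS cis to the C10 methyl, H5 cis to the C10 methyl | C1=C(O[Si](C)(C)C(C)(C)C)C[C@@]2(C)[C@H](CO[Si](c3ccccc3)(c3ccccc3)C(C)(C)C)C(=O)C=C[C@H]2C1(C)C | intermediate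
15 | cis-fused 3-OTBS 2,8-diketone with C6=C7 (3-OTBS cis to the C10 methyl; H5 cis to the C10 methyl) | O([Si](C)(C)C(C)(C)C)[C@@H]1C(=O)C[C@@]2(C)[C@H](CO[Si](c3ccccc3)(c3ccccc3)C(C)(C)C)C(=O)C=C[C@H]2C1(C)C | intermediate
16 | bis(trimethylsilyl) enol ether of 15 (C1=C2–OTMS in ring A; C8–OTMS 5,7-diene in ring B) | O([Si](C)(C)C(C)(C)C)[C@@H]1C(O[Si](C)(C)C)=C[C@@]2(C)[C@H](CO[Si](c3ccccc3)(c3ccccc3)C(C)(C)C)C(O[Si](C)(C)C)=CC=C2C1(C)C | intermediate
17 | β,γ-unsaturated diketone (C5=C6; C2 and C8 ketones; 3-OTBS; 11-OTBDPS) | O([Si](C)(C)C(C)(C)C)[C@@H]1C(=O)C[C@@]2(C)[C@H](CO[Si](c3ccccc3)(c3ccccc3)C(C)(C)C)C(=O)CC=C2C1(C)C | intermediate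
18 | trans-fused saturated 2,8-diketone, C3 epimer of 19 (3-OTBS trans to the C10 methyl) | O([Si](C)(C)C(C)(C)C)[C@H]1C(=O)C[C@@]2(C)[C@H](CO[Si](c3ccccc3)(c3ccccc3)C(C)(C)C)C(=O)CC[C@@H]2C1(C)C | intermediate
19 | trans-fused saturated 2,8-diketone (3S,5S,9R,10R; 3-OTBS and C11 cis to the C10 methyl, H5 trans) | O([Si](C)(C)C(C)(C)C)[C@@H]1C(=O)C[C@@]2(C)[C@H](CO[Si](c3ccccc3)(c3ccccc3)C(C)(C)C)C(=O)CC[C@@H]2C1(C)C | intermediate
20 | C7=C8 enol triflate of 19 (8-OTf) | O([Si](C)(C)C(C)(C)C)[C@@H]1C(=O)C[C@@]2(C)[C@H](CO[Si](c3ccccc3)(c3ccccc3)C(C)(C)C)C(OS(=O)(=O)C(F)(F)F)=CC[C@@H]2C1(C)C | intermediate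
21 | (3S,5S,9R,10R)-3-(tert-butyldimethylsilyloxy)-11-(tert-butyldiphenylsilyloxy)drim-7-en-2-one | O([Si](C)(C)C(C)(C)C)[C@@H]1C(=O)C[C@@]2(C)[C@H](CO[Si](c3ccccc3)(c3ccccc3)C(C)(C)C)C(C)=CC[C@@H]2C1(C)C | intermediate
22 | (3S,5S,9R,10R)-3,11-dihydroxydrim-7-en-2-one | O[C@@H]1C(=O)C[C@@]2(C)[C@H](CO)C(C)=CC[C@@H]2C1(C)C | intermediate
23 | umbelliferone (7-hydroxy-2H-chromen-2-one) | Oc1ccc2ccc(=O)oc2c1 | starting material
24 | (3S,5S,9R,10R)-3-hydroxy-11-(2-oxo-2H-chromen-7-yloxy)drim-7-en-2-one | O[C@@H]1C(=O)C[C@@]2(C)[C@H](COc3ccc4ccc(=O)oc4c3)C(C)=CC[C@@H]2C1(C)C | intermediate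
25 | angelic acid, (Z)-2-methylbut-2-enoic acid | C/C=C(/C)C(=O)O | starting material
26 | angelic 2,4,6-trichlorobenzoic anhydride | C/C=C(/C)C(=O)OC(=O)c1c(Cl)cc(Cl)cc1Cl | intermediate
27 | CNP0111364.1, (3S,5S,9R,10R)-3-angeloyloxy-11-(2-oxo-2H-chromen-7-yloxy)drim-7-en-2-one | C/C=C(/C)C(=O)O[C@@H]1C(=O)C[C@@]2(C)[C@H](COc3ccc4ccc(=O)oc4c3)C(C)=CC[C@@H]2C1(C)C | target

**Step count and risks**

Total step count: 16. Longest linear sequence: 16 steps (from 1; compounds 11, 23 and 25 are bought).

Steps most likely to fail: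

1. Step 8. Zinc insertion at the neopentyl iodide may be sluggish. The silyloxydiene may collapse onto the enone by a Michael–aldol sequence to a bridged bicyclo[2.2.2]octanone, or lose its silyl group before cyclising. The γ-attack may be slow at the congested C4. The fallback changes the electrophile, carries the C3 oxygen in the acyl fragment and sets out from 10. 3-Methylbut-2-en-1-ol is epoxidised by the Sharpless method (tartrate enantiomer chosen for the 2R product) to (R)-(3,3-dimethyloxiran-2-yl)methanol F1. Oxidation with RuCl3/NaIO4 gives (S)-3,3-dimethyloxirane-2-carboxylic acid F2, and EtSH/DCC gives S-ethyl (S)-3,3-dimethyloxirane-2-carbothioate F3. Fukuyama coupling of the alkylzinc 12 (made from 10 as before) with F3 under PdCl2(PPh3)2 catalysis gives the epoxy ketone F4 (the C1–C2 bond). In the same pot after solvent switch, catalytic TBSOTf makes C5 of the dienol ether open the epoxide at its tertiary carbon C4 with silyl transfer to O3. The route is rejoined at 15; compound 14 and step 9 are bypassed, and C3 comes from the epoxide.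

2. Step 10. Removal of the hindered ring-fusion proton at C5 may be slow or the cross-conjugated dienol ether may form instead, so that deconjugation fails. Reconjugation during protonation would return the cis-fused enone. The fallback sets out from 15 and avoids the alkene isomer altogether. Base equilibration through the linear dienolate (DBU, toluene, warm) is used to reach the trans-fused enone F5, which is separated from remaining 15 and recycled. Conjugate reduction of F5 with [(Ph3P)CuH]6 (monovalent copper hydride, Stryker reagent) followed by the DBU stage of step 11 rejoins the route at 19, bypassing steps 10 and 11. This relies on the trans isomer being thermodynamically accessible, which is not assured.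

3. Step 16. Acylation of the hindered α-ketol hydroxyl may be slow, the angeloyl unit may isomerise from Z to E, or base may cause acyl migration. The fallback builds the Z-alkene after acylation and sets out from 24. Esterification with 2-[bis(2,2,2-trifluoroethoxy)phosphoryl]propanoic acid (EDC, DMAP) gives the phosphonate ester F6. Still–Gennari olefination of F6 with acetaldehyde (K2CO3, 18-crown-6, toluene, −20 °C) should give the Z-2-methylbut-2-enoate, rejoining the route at 27.

**Further compounds**

F1 | step 8 | (R)-(3,3-dimethyloxiran-2-yl)methanol | OC[C@H]1OC1(C)C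
F2 | step 8 | (S)-3,3-dimethyloxirane-2-carboxylic acid | OC(=O)[C@H]1OC1(C)C
F3 | step 8 | S-ethyl (S)-3,3-dimethyloxirane-2-carbothioate | CCSC(=O)[C@H]1OC1(C)C
F4 | step 8 | epoxy ketone: (S)-3,3-dimethyloxiran-2-yl ketone on the C1 methylene of the dienol ether 10 skeleton | CC1(C)O[C@@H]1C(=O)C[C@@]2(C)[C@H](CO[Si](c3ccccc3)(c3ccccc3)C(C)(C)C)C(O[Si](C)(C)C(C)(C)C)=CC=C2
F5 | step 10 | trans-fused C5 epimer of 15 (H5 trans to the C10 methyl) | O([Si](C)(C)C(C)(C)C)[C@@H]1C(=O)C[C@@]2(C)[C@H](CO[Si](c3ccccc3)(c3ccccc3)C(C)(C)C)C(=O)C=C[C@@H]2C1(C)C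
F6 | step 16 | 2-[bis(2,2,2-trifluoroethoxy)phosphoryl]propanoate ester of 24 at O3 | CC(C(=O)O[C@@H]1C(=O)C[C@@]2(C)[C@H](COc3ccc4ccc(=O)oc4c3)C(C)=CC[C@@H]2C1(C)C)P(=O)(OCC(F)(F)F)OCC(F)(F)F
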